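(Its constants are invented; the flask was simulated.)

It is tempting to read 1.00 equiv of G as enough for each Z to react, but G is the limiting reagent here and a reacted Z can cost it up to 3 G.

Z 0.10 M; G 1.00 equiv; time 2.5 h

    L + G → X + D (k1 = 0.57 M⁻¹ min⁻¹)
    G + D → G.D (k2 = 1.9 M⁻¹ min⁻¹)
    D ⇌ E (K3 = 0.41, k3 = 0.11 min⁻¹)
    Z ⇌ L, rate k4*(cs4 - [L]) while solid is left; crystals form when [L] > cs4 (cs4 = 42 mM, k4 = 0.15 min⁻¹)
    G + X ⇌ G.X, settled at all times (K5 = 420 M⁻¹)

- given per volume of solution although it is solid: Z
- at the start none of Z is in solution
- what has only dissolved of Z counts as not reacted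
- run time (flask): 2.5 h

- part of the Z that has reacted (what has only dissolved counts as not reacted) at 2.5 h
- share of the unused G that is free and not bound as G.X, at 2.5 h

Step 1 takes one G, the D it gives may take a second as G.D, and the X it gives may hold a third as G.X. Dissolving can supply 6.30 mM min⁻¹ against the 2.39 mM min⁻¹ that step 1 takes at most, so I set [L] at its solubility. D is made at k1[L][G] and removed at k2[G][D], so [G] cancels and [D] levels near 12.6 mM. With E this gives the store, the reacted Z that has cost no second G: 17.8 mM.

Beyond the store each Z costs 2 G even with X released, which gives a ceiling of 58.9%. With X still held it costs 3, which gives a floor of 39.3%. With [L] at its solubility and 3 G lost per Z, I reckon a time constant of 13.9 min for the fall of G, and 4 of these are shorter than the run, so I expect the flask to pass the floor. Past it, call the further reaction y: each further Z frees about 3 X, so [X] is near 3 times y, and [G] is the unused G divided by 3 times K5 times y. So y² grows with time. Taking 0.7 of the floor amount as unused G and starting the clock after 4 time constants gives y = 9.92 mM. My figures are 49.2% and, from 1/(1+K5[X]), 7.41%.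

The forecast said 46% (42% to 50%) and 9% (6% to 14%), since “X is in excess and free G is only a few mM”. The simulation gives 46.0% and 8.71%, and the first lies between floor and ceiling.

At 2.50 h in this flask, G goes into step 1 at 1.2 times the rate at which it goes into G.D, and its half-life by the G.D step, 0.57 h, is shorter than the run. [D] + [E] in this flask then stands at 15.1 mM, against the store of 17.8 mM.

In a neighbour flask with 0.600 equiv of G and the same store, the bracket runs from 25.9% to 38.9%. That flask gives 30.4%.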